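**Conventions and assumptions (remarks on the chemistry)**

- Numbering is biogenetic: ring carbons C1–C10, lactone carbons C11–C12, C13 = acetoxymethyl carbon, C14 = methyl on C10, C15 = methyl on C4, C2′/C3′ = ester carbons. Ring A = C1–C6 and ring B = C1, C6–C10 of the octalin.
- Methyl (2S)-2-methyloxirane-2-carboxylate (27) is assumed to be purchasable as a single enantiomer.
- The sense of induction in steps 2 and 5 is taken from the established behaviour of these catalyst classes. If the first run showed the opposite sense, the catalyst antipode would be used.
- The two hydroxymethyl arms on C11 are diastereotopic, not equivalent, because C7 is stereogenic. They converge once C7 and C11 become trigonal (step 16).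
- A Friedel–Crafts alkylation of anisole with γ-valerolactone passes through a benzylic cation and would give a racemic tetralone. C10 is therefore set by asymmetric hydrogenation (step 2).
- O4 is carried through the ring opening as a trimethylsilyl ether, not a bulkier silyl ether, so that dilute acid frees it within minutes and C1 is capped before a transannular aldol can start.

## Structural features

The target is a hirsutinolide-type sesquiterpenoid. A ten-membered carbocycle (C1–C10) is bridged by an ether oxygen from C4 to C1 (an oxolane whose C1 is a hemiketal) and fused through C6–C7 to a γ-ylidene butenolide (O–C6(=C5)–C7=C11–C12=O). C11 carries the acetoxymethyl carbon C13, and O8 carries a (2R)-3-chloro-2-hydroxy-2-methylpropanoate.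

The ring has four stereocentres: C1 (S), C4 (R), C8 (S) and C10 (R). C1 and C10 are adjacent, C8 and C10 are 1,3-related across C9, and C4 is four bonds from C8 (through C5, C6 and C7). C4 is tied to C1 by the oxygen bridge, so C1 has no freedom once C4 is set. The fifth stereocentre, C2′, is remote and must come from the acyl building block.

Fragile groups are:
- the hemiketal (exchange, ring–chain tautomerism);
- the cross-conjugated enol lactone (hydration, acyl transfer);
- the C13 acetate, which is allylic and sits on the α-carbon of the unsaturated lactone, and is therefore open to SN2′ displacement by nucleophilic amines;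
- the chlorohydrin ester, which closes to a glycidate with base.

The real difficulty is twofold. The medium ring has several trigonal or bridged positions and is poorly suited to end-to-end cyclisation. The remote C4/C8 relationship has no neighbouring-group control.

The key step exploits the fact that C1 (hemiketal carbon) and C6 (enol-lactone carbon) are both at the ketone oxidation level and stand 1,6 across the ten-membered ring. A cyclodecane-1,6-dione is the ozonolysis product of a bicyclo[4.4.0]dec-1(6)-ene. The medium ring can therefore be carried as two fused six-membered rings until the C1=C6 bond is cut. On that octalin, C8 and C10 are set on an ordinary cyclohexene, while C7 and C11 are headed for sp2 and need no lasting control.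

## Logic of the disconnections

34 ⇒ 32 (through 33). The C3′–Cl bond is cut and the C1 hydroxyl is exchanged for methoxyl. The chlorohydrin is base-labile and the hemiketal exchanges easily, so both are unveiled last from an epoxide and a methyl ketal that are inert to the amines and oxidant used before. The forward step needs chloride to attack only the CH2 of the epoxide, in a weakly acidic medium that also hydrolyses the ketal and spares the enol lactone and allylic acetate.

32 ⇒ 31. Water is added back across C5=C6. The ylidene lactone is the anhydro form of a γ-hydroxybutenolide. Only C5 carries hydrogen next to C6, so the forward dehydration has one regiochemical outcome, and the alkene geometry is imposed by the ring.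

31 ⇒ 29 (through 30). The carbonyl oxygen at C12 and the hydroxyl at C6 are removed, which leaves a furan. The furan is a stable carrier of the butenolide in which C7 and C11 are trigonal. The forward oxygenation must place the carbonyl at C12; this is secured because C12 carries the only ring hydrogen.

29 ⇒ 26 + 28, and 28 ⇒ 27. The acyl–O8 bond is cut. The acid is a small, enantiopure epoxide acid, one hydrolysis away from a commercial ester. The forward esterification is placed before the butenolide exists, so that no nucleophilic catalyst meets the later SN2′-prone acetate.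

26 ⇒ 25 ⇒ 22 (through 24 and 23). The O8–Si bond, the C1–OMe bond and the furan C12–O bond are cut. The furan traces to a 1,4-keto aldehyde (C6 ketone, C12 aldehyde). The forward step needs oxidation of one primary alcohol and acid-promoted cyclodehydration without loss of the β-acetoxy group.

22 ⇒ 20 (through 21). The acetyl–O bond is cut. The forward step must acylate exactly one of the two arms of a 1,3-diol; which arm reacts is immaterial.

20 ⇒ 19. The O4–C1 bond and the acetal are cut. The oxygen bridge is a transannular hemiketal of a 4-hydroxy-1,6-dione. The forward step must free O4 faster than the dione can undergo aldol chemistry, and must keep the C8 silyl ether.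

19 ⇒ 17 (through 18). C1 and C6 are reconnected as a C=C bond. This is the strategic simplification: the ten-membered ring becomes an octalin and no macrocyclisation is needed. The forward step demands a single, electron-rich alkene and a cold, neutral work-up.

17 ⇒ 16 ⇒ 15. The O4–Si bond and the C4–C15 bond are cut, leaving a β,γ-unsaturated ketone. The forward methyl addition must avoid enolisation, and its facial selectivity is the weak point of the plan.

15 ⇒ 13 (through 14). Ring A is re-aromatised to an anisole. The forward dissolving-metal reduction leaves exactly the tetrasubstituted C1=C6 bond and a ketone at C4; all other groups must be inert to Li/NH3.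

13 ⇒ 12 ⇒ 11 ⇒ 10. Protecting groups are removed and the two arms are taken back to the ester and lactone carbonyls. The forward steps are reduction, selective 1,3-diol acetalisation and silylation.

10 ⇒ 8 + 9. The C7–C11 bond and the lactone C–O bond are cut. An epoxide and a malonate give C7–C11 and the trans C7/C8 relationship in one step. The forward step must attack the benzylic carbon.

8 ⇒ 7 ⇒ 5. The two epoxide C–O bonds are cut, then the C7=C8 alkene is traced to the ketone. The forward epoxidation must deliver oxygen cis to the C10 methyl.

5 ⇒ 4 ⇒ 3 ⇒ 1 + 2. The aryl–C7 bond, the two C–H bonds at C9/C10 and the C9=C10 bond are cut. The forward sequence is olefination, asymmetric hydrogenation (sets C10) and ring closure ortho to the alkyl chain.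

## Other disconnections considered

**Alternative 1:** The cut is at C5–C6 and C6–C7, so that C6 becomes a dithiane carbon between two epoxide-derived carbinols.
- Forward key step: lithiated 2-(tert-butyldimethylsilyl)-1,3-dithiane A2 opens the monosubstituted epoxide A3 at its CH2 terminus (C7). HMPA then triggers a 1,4-Brook shift of silicon from C6 to O8, and the regenerated C6 carbanion opens the 2,2-disubstituted epoxide A4 at C5. This would give the open-chain C1–C10 array A1 in one flask.
- In its favour: three fragments are joined in one operation and C6 arrives as a masked ketone. C4 and C8 each come from a separately made enantiopure epoxide, so their remote relationship is under reagent control. On this point the alternative is better than the chosen plan, whose weakest stereocentre is C4.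
- Against it here: A1 is acyclic and lacks C11–C13, the C10 stereocentre and the C1 carbonyl. The ten-membered ring would still have to be closed end to end. C7 is an unactivated methylene that must later receive the C11 unit.
- Comparison: structurally it solves the stereochemistry and postpones the ring; the chosen plan solves the ring and leaves C4 exposed. Mechanistically both key steps are polar, well-understood processes of comparable reliability (equal). In step economy the linchpin is superior up to A1 but should be inferior overall, because ring closure, C7 functionalisation and dithiane removal all follow.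

**Alternative 2:** The cut is C8–C9.
- Forward key step: CrCl2 (divalent chromium) reduces the allylic bromide of the furan aldehyde A6 to an allylchromium species. This adds to the C8 aldehyde, closing the ten-membered ring and creating the C8 carbinol of A5.
- In its favour: ring closure and a stereocentre in one mild, chemoselective step. The bicyclic C1/C4 ketal is assembled beforehand, so C4 is fixed inside a small fragment (better than the chosen plan). The silylated furan is a regiochemically unambiguous butenolide precursor, equal in concept to the furan of steps 16–21.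
- Against it here: a ten-membered ring is closed by bond formation under high dilution with a large excess of a chromium salt. The C8 configuration would depend on a macrocyclic transition state and is hard to predict. C10 is left as an exocyclic methylene whose later hydrogenation must be face-selective next to a furan.
- Comparison: structurally it handles C4 better and C8/C10 worse than the chosen plan, which sets both on a cyclohexene before the ring is opened. Mechanistically a ring-forming organochromium addition is less certain than a ring-revealing alkene cleavage. Step economy would be comparable if the two fragments are short.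

**Alternative 3:** The cut removes C12 as carbon monoxide (C11–C12 and C12–O).
- Forward key step: zerovalent palladium, generated from PdCl2(PPh3)2, inserts into the C11–I bond of the Z-β-iodoenone A8. CO insertion gives an acylpalladium species, and Et3N-assisted enolisation of the C6 ketone towards C5 lets the enol oxygen close the lactone. C5=C6 and the butenolide of A7 would arise together.
- In its favour: the complete ylidene butenolide at the correct oxidation level in one step. This is better step economy than the chosen plan, which spends steps 16, 20 and 21 on the same ring. No singlet oxygen is needed. The C5=C6 geometry is ring-controlled in both plans (equal).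
- Against it here: it is an endgame tactic that presupposes the ten-membered ring. A8 needs a tetrasubstituted vinyl iodide of defined geometry inside that ring. Slow oxidative addition at a hindered centre, capture of the acylpalladium by the free hemiketal hydroxyl, and isomerisation of the vinylpalladium are plausible diversions. The silyl groups of A7 must still be exchanged for acetate and the chlorohydrin ester.
- Comparison: structurally it addresses only the lactone, where it is the more direct. Mechanistically the carbonylation is sound but rests on a harder substrate than the furan route. Over the whole synthesis the saving depends on how A8 and its ring are made.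

Key step: step 13

## Route

Step 1
Reactants: 1 4′-methoxyacetophenone; 2 (2-carboxyethyl)triphenylphosphonium bromide
Product: 3 (E)-4-(4-methoxyphenyl)pent-3-enoic acid
Conditions: NaN(SiMe3)2 (2.2 equiv), THF, −20 °C → rt; aq. HCl; recrystallisation
Reagents that add atoms: none
Why: Wittig olefination of an aryl methyl ketone with the carboxylate-bearing ylide forms C9=C10; the E isomer (aryl trans to the CH2CO2H chain) is the expected major product and is purified by crystallisation, because alkene geometry decides the sense of the next step.

Step 2
Reactants: 3 (E)-4-(4-methoxyphenyl)pent-3-enoic acid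
Product: 4 (R)-4-(4-methoxyphenyl)pentanoic acid
Conditions: H2 (6 atm), [Ir(cod)(SIPHOX)][B(C6H3(CF3)2)4] (1 mol %; SIPHOX = chiral spiro phosphine–oxazoline, antipode chosen for the R acid), Et3N (0.5 equiv), MeOH, rt
Reagents that add atoms: none
Why: Carboxy-directed iridium-catalysed asymmetric hydrogenation of a β,γ-unsaturated acid, a substrate class for which these catalysts are highly selective; the carboxylate binds the metal and hydrogen is delivered to one face of the trisubstituted alkene, which sets the benzylic methine that becomes C10.

Step 3
Reactants: 4 (R)-4-(4-methoxyphenyl)pentanoic acid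
Product: 5 (R)-7-methoxy-4-methyl-3,4-dihydronaphthalen-1(2H)-one
Conditions: P2O5/MeSO3H (1:10), rt
Reagents that add atoms: none
Why: Intramolecular Friedel–Crafts acylation; closure can only occur ortho to the alkyl chain (meta to OMe), which puts the ketone at the future C7 and the methoxy group at the future C4, and the benzylic stereocentre has no pathway for enolisation.

Step 4
Reactants: 5 (R)-7-methoxy-4-methyl-3,4-dihydronaphthalen-1(2H)-one
Product: 7 (R)-6-methoxy-1-methyl-1,2-dihydronaphthalene, via benzylic alcohol 6 (not isolated)
Conditions: NaBH4, MeOH, 0 °C; then TsOH·H2O (5 mol %), toluene, 80 °C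
Reagents that add atoms: none
Why: Borohydride reduction followed by acid-catalysed E1 dehydration of the benzylic alcohol gives the styrene-type C7=C8 alkene; the carbinol centre of 6 is destroyed at once, so its configuration is irrelevant.

Step 5
Reactants: 7 (R)-6-methoxy-1-methyl-1,2-dihydronaphthalene
Product: 8 (1R,2S,4R)-1,2-epoxy-7-methoxy-4-methyl-1,2,3,4-tetrahydronaphthalene
Conditions: (R,R)-N,N′-bis(3,5-di-tert-butylsalicylidene)-1,2-cyclohexanediaminomanganese chloride [(R,R)-(salen)MnCl, 4 mol %], aq. NaOCl (pH 11.3), 4-phenylpyridine N-oxide (0.2 equiv), CH2Cl2, 0 °C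
Reagents that add atoms: sodium hypochlorite, [Na+].[O-]Cl
Why: Jacobsen–Katsuki epoxidation of a cis-disubstituted cyclic styrene, the best substrate class for this catalyst; the (R,R) complex is expected to deliver oxygen to the face that gives the (7R,8S) epoxide, cis to the C10 methyl, under reagent control that should outweigh the modest bias of the remote methyl group, and any minor enantiomer of 7 is removed as a diastereomer.

Step 6
Reactants: 8 (1R,2S,4R)-1,2-epoxy-7-methoxy-4-methyl-1,2,3,4-tetrahydronaphthalene; 9 dimethyl malonate
Product: 10 trans-fused lactone ester methyl (3aS,5R,9bS)-8-methoxy-5-methyl-2-oxo-1,2,3a,4,5,9b-hexahydronaphtho[2,1-b]furan-1-carboxylate (C11 epimers)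
Conditions: NaOMe (1.2 equiv), 9 (3 equiv), MeOH, 65 °C; aq. NH4Cl
Reagents that add atoms: none
Why: Malonate–epoxide lactone synthesis: SN2 opening at the benzylic carbon C7 with inversion (trans-diaxial), then lactonisation of the C8 alkoxide onto one ester; this forms C7–C11, places C11 trans to O8 and leaves C8 untouched, and C11 is epimerisable and of no consequence.

Step 7
Reactants: 10 trans-fused lactone ester
Product: 11 2-[(1S,2S,4R)-2-hydroxy-7-methoxy-4-methyl-1,2,3,4-tetrahydronaphthalen-1-yl]propane-1,3-diol
Conditions: LiAlH4, THF, 0 → 50 °C; H2O/NaOH work-up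
Reagents that add atoms: none
Why: Exhaustive hydride reduction of lactone and ester releases the secondary C8 hydroxyl and both primary arms (C12, C13) in one operation, as in the standard reduction of monosubstituted malonates to 2-substituted propane-1,3-diols.

Step 8
Reactants: 11 triol
Product: 12 (1S,2S,4R)-1-(2,2-dimethyl-1,3-dioxan-5-yl)-7-methoxy-4-methyl-1,2,3,4-tetrahydronaphthalen-2-ol
Conditions: Me2C(OMe)2, PPTS (cat.), acetone, rt
Reagents that add atoms: 2,2-dimethoxypropane, COC(C)(C)OC
Why: Acetonide formation under thermodynamic control selects the six-membered 1,3-dioxane of the primary 1,3-diol over a seven-membered acetal that would involve O8, so the C8 hydroxyl stays free.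

Step 9
Reactants: 12 acetonide alcohol
Product: 13 tert-butyldimethylsilyl ether of 12 at O8 (1S,2S,4R)
Conditions: TBSOTf, 2,6-lutidine, CH2Cl2, −78 → 0 °C
Reagents that add atoms: tert-butyldimethylsilyl trifluoromethanesulfonate, CC(C)(C)[Si](C)(C)OS(=O)(=O)C(F)(F)F
Why: Silylation of the remaining secondary alcohol; this silyl ether is chosen because it withstands dissolving-metal reduction, organocerium addition, ozone and the mild acid of step 14.

Step 10
Reactants: 13 silyl ether
Product: 15 (7S,8S,10R)-8-(tert-butyldimethylsilyloxy)-7-(2,2-dimethyl-1,3-dioxan-5-yl)-10-methylbicyclo[4.4.0]dec-1(6)-en-4-one, via dihydroanisole enol ether 14 (not isolated)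
Conditions: Li, NH3(l), t-BuOH, THF, −78 → −33 °C; NH4Cl; then (CO2H)2, THF/H2O, 0 °C
Reagents that add atoms: water, O
Why: Birch reduction of the anisole gives the 2,5-dihydro compound whose remaining ring alkene is the tetrasubstituted C1=C6; oxalic acid hydrolyses the enol ether to the β,γ-unsaturated ketone without conjugation and, being fast at 0 °C, should spare the acetonide. The homobenzylic C8–O bond, the silyl ether and the acetal are inert to Li/NH3.

Step 11
Reactants: 15 β,γ-unsaturated ketone
Product: 16 (4R,7S,8S,10R)-8-(tert-butyldimethylsilyloxy)-7-(2,2-dimethyl-1,3-dioxan-5-yl)-4,10-dimethylbicyclo[4.4.0]dec-1(6)-en-4-ol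
Conditions: CeCl3, MeMgBr, THF, −78 °C; aq. NH4Cl; chromatography (removal of the 4S epimer)
Reagents that add atoms: methylmagnesium bromide, C[Mg]Br
Why: 1,2-Addition of a methylcerium reagent (Imamoto conditions) suppresses enolisation and conjugation of the β,γ-enone; the ketone faces differ only through remote groups, so both C4 epimers are expected, and the 4R isomer (oxygen on the face of O8 and the C10 methyl) is isolated and assigned by NOE or by crystallography of a derivative.

Step 12
Reactants: 16 tertiary alcohol
Product: 17 4-O-trimethylsilyl ether of 16 (4R,7S,8S,10R)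
Conditions: TMSOTf, 2,6-lutidine, CH2Cl2, −78 °C
Reagents that add atoms: trimethylsilyl trifluoromethanesulfonate, C[Si](C)(C)OS(=O)(=O)C(F)(F)F
Why: Silylation of the tertiary alcohol; the trimethylsilyl ether is stable to ozone and a neutral work-up but is cleaved within minutes by dilute acid, so O4 can be released onto C1 at once in step 14.

Step 13
Reactants: 17 octalin silyl ether
Product: 19 (4R,7R,8S,10R)-8-(tert-butyldimethylsilyloxy)-7-(2,2-dimethyl-1,3-dioxan-5-yl)-4,10-dimethyl-4-(trimethylsilyloxy)cyclodecane-1,6-dione, via methoxy hydroperoxide 18 (not isolated)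
Conditions: O3, CH2Cl2/MeOH (4:1), Sudan Red 7B, −78 °C; then Me2S, −78 → 0 °C; pH 7 work-up, kept cold, used crude
Reagents that add atoms: ozone, [O-][O+]=O
Why: Ozone adds as a 1,3-dipole to the only C=C bond, the electron-rich tetrasubstituted C1=C6; cycloreversion of the primary ozonide gives a ketone and a carbonyl oxide, which methanol traps as the α-methoxy hydroperoxide 18 (either regioisomer), and Me2S reduces this to the second ketone. The closest known reaction type is the ozonolysis of bicyclo[4.4.0]dec-1(6)-enes to cyclodecane-1,6-diones. No ring-closing bond is made: the ten-membered ring appears by scission of the bond common to the two six-membered rings, so none of the entropic or transannular cost of a medium-ring cyclisation is paid. No stereocentre is created; C4, C8 and C10 were set on the octalin and are not touched. Chemoselectivity rests on the absence of any other π bond and on stopping at the indicator end-point; silyl ethers and the acetonide are inert. The selectivity that matters lies in the work-up, because C7 and C10 are now α to ketones and O8 is β to C6: transannular aldolisation (C5 enol onto C1), β-elimination of the silyloxy group and epimerisation at C10 are avoided by a cold, neutral, base-free work-up and by taking 19 directly into step 14.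

Step 14
Reactants: 19 cyclodecane-1,6-dione
Product: 20 (1S,4R,7R,8S,10R)-8-(tert-butyldimethylsilyloxy)-7-(1,3-dihydroxypropan-2-yl)-1-hydroxy-4,10-dimethyl-1,4-epoxycyclodecan-6-one
Conditions: AcOH/THF/H2O (3:1:1), 0 °C → rt
Reagents that add atoms: none
Why: Aqueous acetic acid cleaves the tertiary trimethylsilyl ether first and the freed O4 adds across the ring to the C1 ketone (five-membered transannular hemiketal; the C1 configuration follows from C4 because the bridge can only span the ring cis), which removes the C1 carbonyl before aldol chemistry can start; the same medium hydrolyses the acetonide and leaves the hindered secondary silyl ether at O8. Compound 20 is expected to equilibrate with cyclic C6 hemiketals formed by either arm.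

Step 15
Reactants: 20 hemiketal diol
Product: 22 mono-acetate of 20 at one C11 arm (C11 epimers), via cyclic orthoacetate 21 (not isolated)
Conditions: MeC(OMe)3, CSA (5 mol %), CH2Cl2, rt; then H2O/THF, rt
Reagents that add atoms: trimethyl orthoacetate, CC(OC)(OC)OC
Why: Mono-acylation of a 1,3-diol through its cyclic orthoester: acid-catalysed exchange gives the 2-methoxy-2-methyl-1,3-dioxane, whose hydrolysis can only give a monoacetate; the two C11 epimers converge in step 16.

Step 16
Reactants: 22 mono-acetate
Product: 25 (1S,4R,8S,10R)-13-acetoxy-8-(tert-butyldimethylsilyloxy)-1-methoxy-1,4-epoxy furan (furan ring O–C6=C7–C11=C12), via keto aldehyde 23 (not isolated), via furan hemiketal 24 (not isolated)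
Conditions: Dess–Martin periodinane, CH2Cl2, 0 °C → rt; then CSA (10 mol %), 4 Å MS, CH2Cl2, rt; then MeOH, rt
Reagents that add atoms: methanol, CO
Why: Dess–Martin oxidation of the remaining primary alcohol gives a 1,4-keto aldehyde that acid cyclodehydrates to the furan (Paal–Knorr synthesis), erasing the C7 and C11 stereocentres; methanol then converts the C1 hemiketal into its methyl ketal by acid-catalysed exchange, which protects C1 through steps 17–21.

Step 17
Reactants: 25 furan methyl ketal
Product: 26 (1S,4R,8S,10R)-13-acetoxy-8-hydroxy-1-methoxy-1,4-epoxy furan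
Conditions: Bu4NF/AcOH (1:1), THF, 0 °C → rt
Reagents that add atoms: none
Why: Fluoride-mediated desilylation buffered with acetic acid, so that neither the acetate nor the ketal is touched; with C1 locked as the methyl ketal the free C8 hydroxyl cannot compete with O4 for C1.

Step 18
Reactants: 27 methyl (2S)-2-methyloxirane-2-carboxylate
Product: 28 (2S)-2-methyloxirane-2-carboxylic acid
Conditions: LiOH, THF/H2O, 0 °C; NaHSO4 (pH 3), EtOAc extraction
Reagents that add atoms: lithium hydroxide, [Li+].[OH-]
Why: Saponification of the methyl ester; the quaternary stereocentre cannot epimerise and the epoxide, deactivated by the carboxyl group, should survive brief contact with cold dilute acid.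

Step 19
Reactants: 26 furan alcohol; 28 (2S)-2-methyloxirane-2-carboxylic acid
Product: 29 8-O-[(2S)-2-methyloxirane-2-carbonyl] ester of 26
Conditions: EDC·HCl, DMAP (0.2 equiv), CH2Cl2, 0 °C → rt
Reagents that add atoms: none
Why: Steglich esterification of the secondary furylcarbinol with a small epoxy acid; it is done at the furan stage because the C13 acetate of the later butenolide is an SN2′-prone allylic acetate that should not meet a nucleophilic catalyst.

Step 20
Reactants: 29 furan ester
Product: 31 6-hydroxy-6,12-olide (γ-hydroxybutenolide with C7=C11; C6 epimers), via furan endoperoxide 30 (not isolated)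
Conditions: O2, hν (visible), tetraphenylporphyrin (cat.), i-Pr2NEt (1.5 equiv), CH2Cl2, −78 °C → rt
Reagents that add atoms: dioxygen, O=O
Why: [4+2] Cycloaddition of singlet oxygen to the furan gives the 2,5-endoperoxide; the hindered amine removes the only bridgehead hydrogen (H12) in a Kornblum–DeLaMare fragmentation, which puts the carbonyl at C12 and the hydroxyl at C6 and leaves C7=C11 in place (base-directed furan photooxygenation).

Step 21
Reactants: 31 γ-hydroxybutenolide
Product: 32 (1S,4R,5E,8S,10R)-13-acetoxy-1-methoxy-1,4-epoxy-5,7(11)-dien-6,12-olide 8-O-[(2S)-2-methyloxirane-2-carboxylate]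
Conditions: MsCl, Et3N, CH2Cl2, −20 → 0 °C
Reagents that add atoms: none
Why: Dehydration of a γ-hydroxybutenolide: sulfonylation of the pseudo-acid hydroxyl (or of the ring-opened carboxylate) and loss of a C5 proton give the γ-ylidene butenolide; the geometry should be imposed by the ring, because C4 and C7 are joined through a five-atom bridge (O, C1, C10, C9, C8) and a nine-membered ring accommodates only the cis arrangement across C5=C6.

Step 22
Reactants: 32 epoxy ester methyl ketal
Product: 34 CNP0414417.3, via chlorohydrin methyl ketal 33 (not isolated)
Conditions: LiCl (10 equiv), AcOH, THF, rt; then H2O (THF/AcOH/H2O 2:2:1), 30 °C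
Reagents that add atoms: lithium chloride, [Li+].[Cl-]; water, O
Why: Halohydrin formation from an epoxide with LiCl/AcOH: chloride attacks the primary carbon of the 2,2-disubstituted glycidate and the C–O bond at the quaternary carbon stays intact, so the (S)-epoxide becomes the (R)-chlorohydrin by a change of CIP priorities only; added water then hydrolyses the bridged methyl ketal through its cyclic oxocarbenium ion to the hemiketal.

## Compound list

1 | 4′-methoxyacetophenone | COc1ccc(cc1)C(C)=O | starting material
2 | (2-carboxyethyl)triphenylphosphonium bromide | OC(=O)CC[P+](c1ccccc1)(c1ccccc1)c1ccccc1.[Br-] | starting material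
3 | (E)-4-(4-methoxyphenyl)pent-3-enoic acid | COc1ccc(cc1)/C(C)=C/CC(=O)O | intermediate
4 | (R)-4-(4-methoxyphenyl)pentanoic acid | C[C@H](CCC(=O)O)c1ccc(OC)cc1 | intermediate
5 | (R)-7-methoxy-4-methyl-3,4-dihydronaphthalen-1(2H)-one | C[C@@H]1CCC(=O)c2cc(OC)ccc12 | intermediate
6 | (4R)-7-methoxy-4-methyl-1,2,3,4-tetrahydronaphthalen-1-ol (carbinol epimers) | C[C@@H]1CCC(O)c2cc(OC)ccc12 | intermediate (not isolated)
7 | (R)-6-methoxy-1-methyl-1,2-dihydronaphthalene | C[C@@H]1CC=Cc2cc(OC)ccc12 | intermediate
8 | (1R,2S,4R)-1,2-epoxy-7-methoxy-4-methyl-1,2,3,4-tetrahydronaphthalene (7R,8S,10R; epoxide cis to methyl) | C[C@@H]1C[C@@H]2O[C@@H]2c2cc(OC)ccc12 | intermediate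
9 | dimethyl malonate | COC(=O)CC(=O)OC | starting material
10 | methyl (3aS,5R,9bS)-8-methoxy-5-methyl-2-oxo-1,2,3a,4,5,9b-hexahydronaphtho[2,1-b]furan-1-carboxylate (7S,8S,10R; C11 epimers) | COC(=O)C1[C@@H]2[C@@H](OC1=O)C[C@@H](C)c3ccc(OC)cc32 | intermediate
11 | 2-[(1S,2S,4R)-2-hydroxy-7-methoxy-4-methyl-1,2,3,4-tetrahydronaphthalen-1-yl]propane-1,3-diol | OCC(CO)[C@@H]1[C@@H](O)C[C@@H](C)c2ccc(OC)cc21 | intermediate
12 | (1S,2S,4R)-1-(2,2-dimethyl-1,3-dioxan-5-yl)-7-methoxy-4-methyl-1,2,3,4-tetrahydronaphthalen-2-ol | CC1(C)OCC(CO1)[C@@H]2[C@@H](O)C[C@@H](C)c3ccc(OC)cc32 | intermediate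
13 | O8-tert-butyldimethylsilyl ether of 12 | CC1(C)OCC(CO1)[C@@H]2[C@@H](O[Si](C)(C)C(C)(C)C)C[C@@H](C)c3ccc(OC)cc32 | intermediate
14 | 4-methoxy-bicyclo[4.4.0]deca-1(6),3-diene (Birch enol ether; 7S,8S,10R) | CC1(C)OCC(CO1)[C@@H]2[C@@H](O[Si](C)(C)C(C)(C)C)C[C@@H](C)C3=C2CC(OC)=CC3 | intermediate (not isolated)
15 | (7S,8S,10R)-8-(tert-butyldimethylsilyloxy)-7-(2,2-dimethyl-1,3-dioxan-5-yl)-10-methylbicyclo[4.4.0]dec-1(6)-en-4-one | CC1(C)OCC(CO1)[C@@H]2[C@@H](O[Si](C)(C)C(C)(C)C)C[C@@H](C)C3=C2CC(=O)CC3 | intermediate
16 | (4R,7S,8S,10R)-4-hydroxy-4,10-dimethyl analogue of 15 (tertiary alcohol) | CC1(C)OCC(CO1)[C@@H]2[C@@H](O[Si](C)(C)C(C)(C)C)C[C@@H](C)C3=C2C[C@@](O)(C)CC3 | intermediate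
17 | 4-O-trimethylsilyl ether of 16 (octalin, precursor of the key step) | CC1(C)OCC(CO1)[C@@H]2[C@@H](O[Si](C)(C)C(C)(C)C)C[C@@H](C)C3=C2C[C@@](O[Si](C)(C)C)(C)CC3 | intermediate
18 | 1-hydroperoxy-1-methoxy-6-oxo ring-opened compound (one of two regioisomers) | CC1(C)OCC(CO1)[C@@H]2[C@@H](O[Si](C)(C)C(C)(C)C)C[C@@H](C)C(OC)(OO)CC[C@@](C)(O[Si](C)(C)C)CC2=O | intermediate (not isolated)
19 | (4R,7R,8S,10R)-8-(tert-butyldimethylsilyloxy)-7-(2,2-dimethyl-1,3-dioxan-5-yl)-4,10-dimethyl-4-(trimethylsilyloxy)cyclodecane-1,6-dione | CC1(C)OCC(CO1)[C@@H]2[C@@H](O[Si](C)(C)C(C)(C)C)C[C@@H](C)C(=O)CC[C@@](C)(O[Si](C)(C)C)CC2=O | intermediate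
20 | (1S,4R,7R,8S,10R)-8-(tert-butyldimethylsilyloxy)-7-(1,3-dihydroxypropan-2-yl)-1-hydroxy-4,10-dimethyl-1,4-epoxycyclodecan-6-one | OCC(CO)[C@H]1C(=O)C[C@@]2(C)CC[C@](O)(O2)[C@H](C)C[C@@H]1O[Si](C)(C)C(C)(C)C | intermediate
21 | cyclic orthoacetate of 20 (2-methoxy-2-methyl-1,3-dioxan-5-yl at C7) | COC1(C)OCC(CO1)[C@H]2C(=O)C[C@@]3(C)CC[C@](O)(O3)[C@H](C)C[C@@H]2O[Si](C)(C)C(C)(C)C | intermediate (not isolated)
22 | mono-acetate of 20 (C11 epimers) | CC(=O)OCC(CO)[C@H]1C(=O)C[C@@]2(C)CC[C@](O)(O2)[C@H](C)C[C@@H]1O[Si](C)(C)C(C)(C)C | intermediate
23 | 12-aldehyde of 22 (1,4-keto aldehyde) | CC(=O)OCC(C=O)[C@H]1C(=O)C[C@@]2(C)CC[C@](O)(O2)[C@H](C)C[C@@H]1O[Si](C)(C)C(C)(C)C | intermediate (not isolated)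
24 | (1S,4R,8S,10R)-13-acetoxy-8-(tert-butyldimethylsilyloxy)-1-hydroxy-1,4-epoxy furan | CC(=O)OCc1coc2C[C@@]3(C)CC[C@](O)(O3)[C@H](C)C[C@H](O[Si](C)(C)C(C)(C)C)c12 | intermediate (not isolated)
25 | 1-O-methyl ketal of 24 | CC(=O)OCc1coc2C[C@@]3(C)CC[C@](OC)(O3)[C@H](C)C[C@H](O[Si](C)(C)C(C)(C)C)c12 | intermediate
26 | 8-hydroxy furan methyl ketal | CC(=O)OCc1coc2C[C@@]3(C)CC[C@](OC)(O3)[C@H](C)C[C@H](O)c12 | intermediate
27 | methyl (2S)-2-methyloxirane-2-carboxylate | COC(=O)[C@]1(C)CO1 | starting material
28 | (2S)-2-methyloxirane-2-carboxylic acid | OC(=O)[C@]1(C)CO1 | intermediate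
29 | 8-O-[(2S)-2-methyloxirane-2-carbonyl] furan methyl ketal | CC(=O)OCc1coc2C[C@@]3(C)CC[C@](OC)(O3)[C@H](C)C[C@H](OC(=O)[C@]4(C)CO4)c12 | intermediate
30 | 6,12-endoperoxide of 29 (2,3,7-trioxabicyclo[2.2.1]hept-5-ene) | CC(=O)OCC1=C2C4(C[C@@]3(C)CC[C@](OC)(O3)[C@H](C)C[C@@H]2OC(=O)[C@]5(C)CO5)OOC1O4 | intermediate (not isolated)
31 | 6-hydroxy-7(11)-en-6,12-olide (γ-hydroxybutenolide; C6 epimers) | CC(=O)OCC1=C2C(O)(C[C@@]3(C)CC[C@](OC)(O3)[C@H](C)C[C@@H]2OC(=O)[C@]4(C)CO4)OC1=O | intermediate
32 | (1S,4R,5E,8S,10R)-1-O-methyl 5,7(11)-dien-6,12-olide 8-O-[(2S)-2-methyloxirane-2-carboxylate] | CC(=O)OCC1=C2/C(=C\[C@@]3(C)CC[C@](OC)(O3)[C@H](C)C[C@@H]2OC(=O)[C@]4(C)CO4)OC1=O | intermediate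
33 | 1-O-methyl ketal of the target (chlorohydrin ester) | CC(=O)OCC1=C2/C(=C\[C@@]3(C)CC[C@](OC)(O3)[C@H](C)C[C@@H]2OC(=O)[C@@](C)(O)CCl)OC1=O | intermediate (not isolated)
34 | CNP0414417.3: (1S,4R,5E,8S,10R)-13-acetoxy-1-hydroxy-1,4-epoxy-5,7(11)-dien-6,12-olide 8-O-[(2R)-3-chloro-2-hydroxy-2-methylpropanoate] | CC(=O)OCC1=C2/C(=C\[C@@]3(C)CC[C@](O)(O3)[C@H](C)C[C@@H]2OC(=O)[C@@](C)(O)CCl)OC1=O | target

## Step count and risk assessment

Total: 22 steps. Longest linear sequence: 21 steps (steps 1–17 and 19–22); step 18 is a one-step branch.

**Step 13 (key step).** The likely failures are incomplete reduction of the peroxidic intermediate, and then, once the dione exists, transannular aldolisation, β-elimination of the C8 silyloxy group or epimerisation at C10 during work-up, because the product has two enolisable ketones held close across the ring. The fallback avoids peroxides and any protic work-up. It sets out from 17: OsO4·TMEDA in CH2Cl2 at −78 °C, followed by reductive release of the osmate, would give the cis-1,6-diol F1. Glycol cleavage of F1 with Pb(OAc)4 in CH2Cl2 at −20 °C returns to the route at 19.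

**Step 11.** Poor facial selectivity is expected, since the two faces of the C4 ketone are distinguished only by substituents four or more bonds away; at worst half of the material is lost as the 4S epimer. The fallback delivers oxygen instead of carbon to the more accessible face, and should therefore be stereocomplementary. It sets out from 15: methylenation with Cp2TiMe2 (toluene, 65 °C, non-basic) would give the 4-methylene octalin F2. Mukaiyama hydration of F2 (Mn(dpm)3, PhSiH3, O2, i-PrOH, then PPh3), which should spare the hindered tetrasubstituted alkene, returns to the route at 16.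

**Step 6.** The nucleophile may attack C8 instead of the benzylic C7, or the base may isomerise the epoxide, because a soft SN2 nucleophile responds to sterics as well as to benzylic activation. The fallback uses a Lewis-acidic enolate, whose opening is governed by the benzylic position, and builds C11–C13 separately. It sets out from 8: the aluminium enolate of tert-butyl acetate (LiN(iPr)2, then Et2AlCl, THF, −78 → 0 °C) would give the γ-hydroxy ester F3. Double deprotonation of F3 and trapping with gaseous formaldehyde would give the α-hydroxymethyl ester F4, and LiAlH4 reduction of F4 returns to the route at 11.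

**Step 5.** The facial selectivity may erode if catalyst and substrate preferences are mismatched, since the pseudoaxial C10 methyl shields the face the catalyst must use. The fallback is substrate-controlled and turns that shielding to advantage. It sets out from 7: NBS in aqueous acetone should form the bromonium ion anti to the methyl group and give the trans-bromohydrin F5 (hydroxyl at C7, bromine at C8). K2CO3 in MeOH then closes F5 with inversion at C8 and returns to the route at 8.

**Step 16.** The β-acetoxy aldehyde may lose acetic acid (E1cB) before the furan closes, or the oxidation may over-run. The fallback forms the five-membered ring before the oxidation level is raised, so no free aldehyde is present. It sets out from 22: acid-catalysed cyclodehydration of the γ-hydroxy ketone (PPTS, toluene, 4 Å MS, 60 °C) would give the 4,5-dihydrofuran F6. Dehydrogenation of F6 with DDQ returns to the route at 24, which is ketalised as in the last stage of step 16.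

**Step 22.** Water may compete with chloride for the epoxide, the ketal may hydrolyse sluggishly, or the allylic acetate may be lost, because two transformations are asked of one mildly acidic medium on the complete molecule. The fallback attaches the finished, protected side chain instead. It sets out from 26 and 28. Concentrated HCl would convert 28 into (2R)-3-chloro-2-hydroxy-2-methylpropanoic acid F7. Silylation (Et3SiOTf, 2,6-lutidine, then mild aqueous cleavage of the silyl ester) would give the 2-O-triethylsilyl acid F8. Esterification of 26 with F8 under the conditions of step 19 would give the furan ester F9. The conditions of step 20 would give the endoperoxide F10 and then the hydroxybutenolide F11, and those of step 21 the ylidene butenolide F12. Aqueous HF in MeCN would remove the silyl group from F12 and hydrolyse the ketal, returning to the route at 34.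

## Further compounds

F1 | step 13 | cis-1,6-diol from dihydroxylation of 17 (face of addition not specified) | CC1(C)OCC(CO1)[C@@H]2[C@@H](O[Si](C)(C)C(C)(C)C)C[C@@H](C)C3(O)C2(O)C[C@@](O[Si](C)(C)C)(C)CC3
F2 | step 11 | (7S,8S,10R)-4-methylene octalin | CC1(C)OCC(CO1)[C@@H]2[C@@H](O[Si](C)(C)C(C)(C)C)C[C@@H](C)C3=C2CC(=C)CC3
F3 | step 6 | tert-butyl 2-[(1S,2S,4R)-2-hydroxy-7-methoxy-4-methyl-1,2,3,4-tetrahydronaphthalen-1-yl]acetate | CC(C)(C)OC(=O)C[C@@H]1[C@@H](O)C[C@@H](C)c2ccc(OC)cc21
F4 | step 6 | tert-butyl 3-hydroxy-2-[(1S,2S,4R)-2-hydroxy-7-methoxy-4-methyl-1,2,3,4-tetrahydronaphthalen-1-yl]propanoate (C11 epimers) | CC(C)(C)OC(=O)C(CO)[C@@H]1[C@@H](O)C[C@@H](C)c2ccc(OC)cc21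
F5 | step 5 | trans-bromohydrin of 7 (1-hydroxy cis to methyl, 2-bromo trans to methyl) | C[C@@H]1C[C@@H](Br)[C@H](O)c2cc(OC)ccc12
F6 | step 16 | 4,5-dihydrofuran (C6=C7 enol ether) from 22 (C11 epimers) | CC(=O)OCC1COC2=C1[C@@H](O[Si](C)(C)C(C)(C)C)C[C@@H](C)[C@]3(O)CC[C@@](C)(O3)C2
F7 | step 22 | (2R)-3-chloro-2-hydroxy-2-methylpropanoic acid | OC(=O)[C@@](C)(O)CCl
F8 | step 22 | (2R)-3-chloro-2-methyl-2-(triethylsilyloxy)propanoic acid | OC(=O)[C@@](C)(O[Si](CC)(CC)CC)CCl
F9 | step 22 | 8-O-[(2R)-3-chloro-2-methyl-2-(triethylsilyloxy)propanoyl] furan methyl ketal | CC(=O)OCc1coc2C[C@@]3(C)CC[C@](OC)(O3)[C@H](C)C[C@H](OC(=O)[C@@](C)(O[Si](CC)(CC)CC)CCl)c12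
F10 | step 22 | 6,12-endoperoxide of F9 | CC(=O)OCC1=C2C4(C[C@@]3(C)CC[C@](OC)(O3)[C@H](C)C[C@@H]2OC(=O)[C@@](C)(O[Si](CC)(CC)CC)CCl)OOC1O4
F11 | step 22 | γ-hydroxybutenolide from F10 (C6 epimers) | CC(=O)OCC1=C2C(O)(C[C@@]3(C)CC[C@](OC)(O3)[C@H](C)C[C@@H]2OC(=O)[C@@](C)(O[Si](CC)(CC)CC)CCl)OC1=O
F12 | step 22 | 1-O-methyl, 2′-O-triethylsilyl derivative of the target | CC(=O)OCC1=C2/C(=C\[C@@]3(C)CC[C@](OC)(O3)[C@H](C)C[C@@H]2OC(=O)[C@@](C)(O[Si](CC)(CC)CC)CCl)OC1=O
A1 | alternative 1 | acyclic C1–C10 dithiane carbinol (product of the linchpin coupling) | C=CC[C@@](C)(O)CC1(SCCCS1)C[C@@H](O[Si](C)(C)C(C)(C)C)CC#C[Si](C)(C)C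
A2 | alternative 1 | 2-(tert-butyldimethylsilyl)-1,3-dithiane | CC(C)(C)[Si](C)(C)C1SCCCS1
A3 | alternative 1 | (S)-trimethyl[3-(oxiran-2-yl)prop-1-yn-1-yl]silane | C1O[C@H]1CC#C[Si](C)(C)C
A4 | alternative 1 | (R)-2-methyl-2-(prop-2-en-1-yl)oxirane | C=CC[C@]1(C)CO1
A5 | alternative 2 | furan-fused ten-membered C8 carbinol with C10 exo-methylene | C[Si](C)(C)c1oc2C[C@@]3(C)CC[C@](OC)(O3)C(=C)C[C@H](O)c2c1COC(C)=O
A6 | alternative 2 | open-chain furan aldehyde with C9 allylic bromide | C[Si](C)(C)c1oc(C[C@@]2(C)CC[C@](OC)(O2)C(=C)CBr)c(C=O)c1COC(C)=O
A7 | alternative 3 | bis-silyl ether of the tricyclic ylidene butenolide core | CC(C)(C)[Si](C)(C)OCC1=C2/C(=C\[C@@]3(C)CC[C@](O)(O3)[C@H](C)C[C@@H]2O[Si](C)(C)C(C)(C)C)OC1=O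
A8 | alternative 3 | macrocyclic Z-β-iodoenone (C6 ketone, C7=C11 iodide) | CC(C)(C)[Si](C)(C)OC/C(I)=C1/C(=O)C[C@@]2(C)CC[C@](O)(O2)[C@H](C)C[C@@H]1O[Si](C)(C)C(C)(C)C
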